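## Retrosynthetic overview

1. The acid comes from its methyl ester. The 8-phenyloctyl chain is attached to C6 last, by Wittig olefination of a C6 aldehyde, and one diimide reduction saturates this alkene together with the ring C4=C5 bond.
2. Key disconnection C3–C4: the 3,6-dihydro-1,2-dioxine arises by a catalytic "peroxy silyl-Prins ring switch" of a 1,2,4-trioxane carrying a (Z)-2-silylvinyl group on C6. The trioxane C3–O4 bond ionises, C4 attacks C3, and silicon moves to the freed oxygen.
3. Enabling feature: C3 of the 1,2-dioxane is both a peroxide carbon and the keto carbon of a levulinic acid unit (CH3–C–CH2CH2CO2H), so it can become a peroxycarbenium ion. The C4–C5 bridge is unsubstituted and can be carried as a cis-vinylsilane. C3 and C6 bear no hydrogen, so the O–O bond survives base, ylide and oxidant.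
4. The trioxane is the ketal of methyl levulinate with a β-hydroxy hydroperoxide. That hydroperoxide is made by invertive perhydrolysis of a vinylsilane epoxide derived from (S)-2-methylglycidol, which is the source of C6.
5. Ring order: oxirane (bought) → 1,2,4-trioxane (temporary) → 3,6-dihydro-1,2-dioxine (key step) → 1,2-dioxane.

Key step: step 7

Assumption: the peroxide ring is numbered O1–O2–C3–C4–C5–C6 with C3 bearing the propanoic acid chain, and (S)-2-methylglycidol and (7-bromoheptyl)benzene are taken as purchasable.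

## Route

Step 1
Reactants: 1 (S)-2-methylglycidol
Product: 2 (R)-2-methyloxirane-2-carbaldehyde
Conditions: TEMPO (10 mol %), PhI(OAc)2, CH2Cl2, rt; solution used directly
Reagents that add atoms: none
Why: Oxoammonium (TEMPO) oxidation of a primary alcohol stops at the aldehyde, and the quaternary epoxide carbon has no α-hydrogen, so the bought stereocentre cannot epimerise.

Step 2
Reactants: 2 (R)-2-methyloxirane-2-carbaldehyde
Product: 3 (S)-2-(2,2-dibromoethenyl)-2-methyloxirane
Conditions: CBr4, PPh3, Zn, CH2Cl2, 0 °C → rt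
Reagents that add atoms: carbon tetrabromide, BrC(Br)(Br)Br
Why: This is the first stage of the Corey–Fuchs sequence (Ramirez dibromo-olefination), with zinc taking up the bromine so that no bromophosphonium species is left to open the epoxide.

Step 3
Reactants: 3 (S)-2-(2,2-dibromoethenyl)-2-methyloxirane
Product: 5 (S)-trimethyl[(2-methyloxiran-2-yl)ethynyl]silane, via lithium acetylide 4 (not isolated)
Conditions: n-BuLi (2.1 equiv), THF, −78 °C; then Me3SiCl, −78 °C → rt
Reagents that add atoms: chlorotrimethylsilane, C[Si](C)(C)Cl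
Why: In the second stage of the Corey–Fuchs sequence, Br/Li exchange, a Fritsch–Buttenberg–Wiechell shift and deprotonation give acetylide 4, which is C-silylated before it can touch the hindered epoxide at low temperature.

Step 4
Reactants: 5 (S)-trimethyl[(2-methyloxiran-2-yl)ethynyl]silane
Product: 6 (S)-trimethyl[(Z)-2-(2-methyloxiran-2-yl)ethenyl]silane
Conditions: H2 (1 atm), Lindlar catalyst, quinoline, hexane, rt
Reagents that add atoms: none
Why: Lindlar semi-hydrogenation adds H2 syn to the silylalkyne and so gives the (Z)-vinylsilane that the ring closure needs, and the poisoned catalyst should spare the epoxide.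

Step 5
Reactants: 6 (S)-trimethyl[(Z)-2-(2-methyloxiran-2-yl)ethenyl]silane
Product: 7 (2R,3Z)-2-hydroperoxy-2-methyl-4-(trimethylsilyl)but-3-en-1-ol
Conditions: anhydrous ethereal H2O2 (excess), phosphomolybdic acid (3 mol %), Et2O, 0 °C
Reagents that add atoms: hydrogen peroxide, OO
Why: Mo(VI)-catalysed perhydrolysis of a 2,2-disubstituted vinyl epoxide is the reaction type that converts 2-methyl-2-vinyloxirane into its 1,2-hydroxy hydroperoxide; H2O2 attacks the tertiary allylic carbon from the back of the C–O bond, so C6 is set by inversion of the glycidol centre.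

Step 6
Reactants: 7 (2R,3Z)-2-hydroperoxy-2-methyl-4-(trimethylsilyl)but-3-en-1-ol; 8 methyl levulinate
Product: 9 methyl 3-{(6R)-3,6-dimethyl-6-[(Z)-2-(trimethylsilyl)ethenyl]-1,2,4-trioxan-3-yl}propanoate (both C3 epimers)
Conditions: p-TsOH·H2O (5 mol %), 4 Å MS, CH2Cl2, 0 °C → rt
Reagents that add atoms: none
Why: Acid-catalysed condensation of a β-hydroxy hydroperoxide with a ketone is the standard route to 1,2,4-trioxanes; the ring masks OOH and OH together and installs the ketal leaving group at C3, whose configuration is irrelevant because step 7 erases it.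

Step 7
Reactants: 9 methyl 3-{(6R)-3,6-dimethyl-6-[(Z)-2-(trimethylsilyl)ethenyl]-1,2,4-trioxan-3-yl}propanoate
Product: 12 methyl 3-[(3S,6R)-6-(hydroxymethyl)-3,6-dimethyl-3,6-dihydro-1,2-dioxin-3-yl]propanoate, via peroxycarbenium ion 10 (not isolated), via trimethylsilyl ether 11 (not isolated)
Conditions: confined chiral imidodiphosphorimidate acid (IDPi, 5 mol %, enantiomer picked in a screen), methallyl-SiMe3 (5 mol %, activator), CH2Cl2, −78 → −40 °C; then MeOH, PPTS (cat.), 0 °C
Reagents that add atoms: none
Why: Proposed new method: the silylium form of the chiral acid binds O4, the most basic oxygen of trioxane 9, the C3–O4 bond ionises to the levulinate-derived peroxycarbenium ion 10 (both C3 epimers of 9 converge on it), the silicon-bearing carbon C4 of the (Z)-vinylsilane attacks C3, and the β-silyl cation sheds Me3Si+, which restarts the cycle, so that 9 isomerises to silyl ether 11 without any added atom. The closest known reaction types are the Lewis-acid reaction of monoperoxyketals with allylsilanes through peroxycarbenium ions (also intramolecular, giving 1,2-dioxanes) and the silyl-Prins cyclisation of (Z)-4-silylbut-3-enyl oxocarbenium ions to 5,6-dihydro-2H-pyrans, of which this is the analogue with one ring CH2 replaced by the second peroxide oxygen. The 3,6-dihydro-1,2-dioxine closes 6-endo-trig with the vinylsilane C=C inside the new ring, which demands the Z geometry, while the temporary 1,2,4-trioxane opens in the same event. C3 is the only new stereocentre: its face is chosen by the confined chiral anion paired with 10 (silylium counter-anion catalysis of this kind is known for aliphatic oxocarbenium ions and can tell methyl from ethyl on a small ketone), and the chair-like transition state with C–Si and the C6 methyl axial and both CH2OSiMe3 and the ester chain equatorial leads to the same trans-dimethyl isomer, so catalyst and substrate should be matched, while C6 is not touched. The step needs ionisation at the ketal C3–O4 bond rather than at the tertiary allylic C6–O1 bond or the O–O bond, and C–C bonding at C4 rather than C5; the first is secured by the higher basicity of the ether oxygen, the stabilised peroxycarbenium ion, the low temperature and the non-nucleophilic anion, the second by the β-silicon effect, which disfavours the 5-exo path to an α-silyl cation. Mild methanolysis then frees alcohol 12, the handle for the side chain.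

Step 8
Reactants: 12 methyl 3-[(3S,6R)-6-(hydroxymethyl)-3,6-dimethyl-3,6-dihydro-1,2-dioxin-3-yl]propanoate
Product: 13 methyl 3-[(3S,6R)-6-formyl-3,6-dimethyl-3,6-dihydro-1,2-dioxin-3-yl]propanoate
Conditions: Dess–Martin periodinane, CH2Cl2, 0 °C → rt
Reagents that add atoms: none
Why: Dess–Martin oxidation is a neutral two-electron oxidation known to leave dialkyl peroxides and alkenes alone, and the aldehyde formed has no α-hydrogen.

Step 9
Reactants: 14 (7-bromoheptyl)benzene
Product: 15 triphenyl(7-phenylheptyl)phosphonium bromide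
Conditions: PPh3, MeCN, reflux
Reagents that add atoms: triphenylphosphine, c1ccc(cc1)P(c1ccccc1)c1ccccc1
Why: This is the SN2 quaternisation of triphenylphosphine by a primary bromide.

Step 10
Reactants: 13 methyl 3-[(3S,6R)-6-formyl-3,6-dimethyl-3,6-dihydro-1,2-dioxin-3-yl]propanoate; 15 triphenyl(7-phenylheptyl)phosphonium bromide
Product: 17 methyl 3-{(3S,6S)-3,6-dimethyl-6-[(Z)-8-phenyloct-1-enyl]-3,6-dihydro-1,2-dioxin-3-yl}propanoate, via phosphonium ylide 16 (not isolated)
Conditions: 15, NaHMDS, THF, 0 °C; then 13, −78 → 0 °C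
Reagents that add atoms: none
Why: Wittig olefination with a lithium-free non-stabilised ylide is known to tolerate peroxides; the fast cycloaddition at −78 °C should outrun attack on the ester, the aldehyde cannot enolise, and the alkene geometry does not matter.

Step 11
Reactants: 17 methyl 3-{(3S,6S)-3,6-dimethyl-6-[(Z)-8-phenyloct-1-enyl]-3,6-dihydro-1,2-dioxin-3-yl}propanoate
Product: 18 methyl 3-[(3R,6S)-3,6-dimethyl-6-(8-phenyloctyl)-1,2-dioxan-3-yl]propanoate
Conditions: KO2CN=NCO2K (excess, in portions), AcOH, MeOH/CH2Cl2, 0 °C → rt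
Reagents that add atoms: none
Why: Diimide transfers H2 concertedly to C=C bonds only and is the standard way to saturate 3,6-dihydro-1,2-dioxines without O–O cleavage; both alkenes are reduced and no stereocentre is touched (the C3 descriptor changes from S to R only through CIP ranking).

Step 12
Reactants: 18 methyl 3-[(3R,6S)-3,6-dimethyl-6-(8-phenyloctyl)-1,2-dioxan-3-yl]propanoate
Product: 19 3-[(3R,6S)-3,6-dimethyl-6-(8-phenyloctyl)-1,2-dioxan-3-yl]propanoic acid
Conditions: LiOH, THF/H2O, rt; then 1 M HCl
Reagents that add atoms: lithium hydroxide, [Li+].[OH-]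
Why: This is a saponification; the 3,3,6,6-tetrasubstituted 1,2-dioxane has no hydrogen on its peroxide carbons, so base-induced Kornblum–DeLaMare fragmentation is impossible.

## Compound list

1 | (S)-2-methylglycidol | C[C@@]1(CO1)CO | starting material
2 | (R)-2-methyloxirane-2-carbaldehyde | C[C@@]1(CO1)C=O | intermediate
3 | (S)-2-(2,2-dibromoethenyl)-2-methyloxirane | C[C@@]1(CO1)C=C(Br)Br | intermediate
4 | lithium acetylide of (S)-2-ethynyl-2-methyloxirane | C[C@@]1(CO1)C#C[Li] | intermediate
5 | (S)-trimethyl[(2-methyloxiran-2-yl)ethynyl]silane | C[C@@]1(CO1)C#C[Si](C)(C)C | intermediate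
6 | (S)-trimethyl[(Z)-2-(2-methyloxiran-2-yl)ethenyl]silane | C[C@@]1(CO1)/C=C\[Si](C)(C)C | intermediate
7 | (2R,3Z)-2-hydroperoxy-2-methyl-4-(trimethylsilyl)but-3-en-1-ol | C[C@](OO)(CO)/C=C\[Si](C)(C)C | intermediate
8 | methyl levulinate | COC(=O)CCC(C)=O | starting material
9 | methyl 3-{(6R)-3,6-dimethyl-6-[(Z)-2-(trimethylsilyl)ethenyl]-1,2,4-trioxan-3-yl}propanoate, both C3 epimers | C[C@@]1(/C=C\[Si](C)(C)C)COC(C)(CCC(=O)OC)OO1 | intermediate
10 | peroxycarbenium ion from O4-silylation and C3–O4 ionisation of 9 (ion pair with the chiral anion) | COC(=O)CCC(C)=[O+]O[C@@](C)(CO[Si](C)(C)C)/C=C\[Si](C)(C)C | intermediate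
11 | methyl 3-{(3S,6R)-3,6-dimethyl-6-[(trimethylsilyloxy)methyl]-3,6-dihydro-1,2-dioxin-3-yl}propanoate | C[C@]1(CO[Si](C)(C)C)C=C[C@](C)(CCC(=O)OC)OO1 | intermediate
12 | methyl 3-[(3S,6R)-6-(hydroxymethyl)-3,6-dimethyl-3,6-dihydro-1,2-dioxin-3-yl]propanoate | C[C@]1(CO)C=C[C@](C)(CCC(=O)OC)OO1 | intermediate
13 | methyl 3-[(3S,6R)-6-formyl-3,6-dimethyl-3,6-dihydro-1,2-dioxin-3-yl]propanoate | C[C@]1(C=O)C=C[C@](C)(CCC(=O)OC)OO1 | intermediate
14 | (7-bromoheptyl)benzene | BrCCCCCCCc1ccccc1 | starting material
15 | triphenyl(7-phenylheptyl)phosphonium bromide | [Br-].c1ccc(cc1)CCCCCCC[P+](c1ccccc1)(c1ccccc1)c1ccccc1 | intermediate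
16 | triphenyl(7-phenylheptylidene)phosphorane | c1ccc(cc1)CCCCCCC=P(c1ccccc1)(c1ccccc1)c1ccccc1 | intermediate
17 | methyl 3-{(3S,6S)-3,6-dimethyl-6-[(Z)-8-phenyloct-1-enyl]-3,6-dihydro-1,2-dioxin-3-yl}propanoate | C[C@]1(/C=C\CCCCCCc2ccccc2)C=C[C@](C)(CCC(=O)OC)OO1 | intermediate
18 | methyl 3-[(3R,6S)-3,6-dimethyl-6-(8-phenyloctyl)-1,2-dioxan-3-yl]propanoate | C[C@]1(CCCCCCCCc2ccccc2)CC[C@](C)(CCC(=O)OC)OO1 | intermediate
19 | 3-[(3R,6S)-3,6-dimethyl-6-(8-phenyloctyl)-1,2-dioxan-3-yl]propanoic acid | C[C@]1(CCCCCCCCc2ccccc2)CC[C@](C)(CCC(=O)O)OO1 | target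

Total step count: 12. Longest linear sequence: 11 (steps 1–8 and 10–12).

## Steps most likely to fail

**Step 7 (Proposed new method).**
- Heterolysis of the tertiary allylic C6–O1 bond or a Hock-type O–O cleavage may outrun attack by the weakly nucleophilic, hindered vinylsilane.
- The chiral anion may also discriminate poorly between the two faces of C3.
- The fallback gives up the C–C closure and builds the ring through its two C–O bonds by epoxide perhydrolysis, which is known chemistry for 1,2-dioxanes. It sets out from dibromide 3 and comes back at ester 18.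
- Acetylide 4, made from 3 as in step 3, is added to chloroacetone to give the chlorohydrin 1-chloro-2-methyl-4-[(2S)-2-methyloxiran-2-yl]but-3-yn-2-ol F1 as two epimers.
- K2CO3 closes the second epoxide, and chromatography separates the meso isomer from the C2-symmetric 1,2-bis[(2S)-2-methyloxiran-2-yl]ethyne F2.
- Lindlar hydrogenation gives (Z)-1,2-bis[(2S)-2-methyloxiran-2-yl]ethene F3.
- H2O2 with phosphomolybdic acid opens one tertiary allylic epoxide with inversion to the hydroperoxy epoxide F4. This opens the second epoxide 6-exo at its tertiary carbon, again with inversion, to the C2-symmetric [(3R,6R)-3,6-dimethyl-3,6-dihydro-1,2-dioxine-3,6-diyl]dimethanol F5.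
- The two CH2OH groups are homotopic, so mono-oxidation (TEMPO, one equivalent of PhI(OAc)2) gives a single hydroxy aldehyde F6.
- Ph3P=CHCO2Me gives the hydroxy enoate F7, Dess–Martin oxidation gives the formyl enoate F8, and ylide 16 gives the triene ester F9.
- Diimide saturates all three C=C bonds of F9 to give 18.

**Step 5.**
- The opening may drift towards an allyl-cation pathway with partial loss of configuration at C6. SN2′ attack at the silyl-bearing carbon and Z→E isomerisation are also possible.
- The fallback moves the perhydrolysis to the alkynyl epoxide, whose propargylic carbon ionises far less readily, and makes the vinylsilane afterwards. It sets out from 5 and comes back at 9.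
- Compound 5 with H2O2 and phosphomolybdic acid gives (2R)-2-hydroperoxy-2-methyl-4-(trimethylsilyl)but-3-yn-1-ol F10.
- Condensation with 8 as in step 6 gives the alkynyl trioxane F11.
- Syn hydroboration with dicyclohexylborane, which places boron on the silicon-bearing carbon and belongs to a reagent class that 1,2,4-trioxanes are known to survive, gives the alkenylborane F12.
- Protonolysis of F12 with AcOH, with retention of geometry, gives 9.

**Step 4.**
- Over-reduction, hydrogenolysis of the propargylic or allylic C–O bond, or stalled uptake at the hindered silylalkyne may spoil the semi-hydrogenation.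
- The fallback sets the Z geometry by olefination instead of reduction. It sets out from aldehyde 2 and comes back at 6.
- Stork–Zhao olefination (Ph3P+CH2I I−, NaHMDS, THF/HMPA, −78 °C) gives (S)-2-[(Z)-2-iodoethenyl]-2-methyloxirane F13.
- I/Li exchange with t-BuLi at −78 °C gives the configurationally stable (Z)-vinyllithium F14, which is quenched with Me3SiCl to give 6.

## Further compounds

F1 | step 7 | 1-chloro-2-methyl-4-[(2S)-2-methyloxiran-2-yl]but-3-yn-2-ol (both carbinol epimers) | C[C@@]1(CO1)C#CC(C)(O)CCl
F2 | step 7 | 1,2-bis[(2S)-2-methyloxiran-2-yl]ethyne | C[C@@]1(CO1)C#C[C@@]2(C)CO2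
F3 | step 7 | (Z)-1,2-bis[(2S)-2-methyloxiran-2-yl]ethene | C[C@@]1(CO1)/C=C\[C@@]2(C)CO2
F4 | step 7 | (2R,3Z)-2-hydroperoxy-2-methyl-4-[(2S)-2-methyloxiran-2-yl]but-3-en-1-ol | C[C@](OO)(CO)/C=C\[C@@]1(C)CO1
F5 | step 7 | [(3R,6R)-3,6-dimethyl-3,6-dihydro-1,2-dioxine-3,6-diyl]dimethanol | C[C@]1(CO)C=C[C@](C)(CO)OO1
F6 | step 7 | (3R,6R)-6-(hydroxymethyl)-3,6-dimethyl-3,6-dihydro-1,2-dioxine-3-carbaldehyde | C[C@]1(CO)C=C[C@](C)(C=O)OO1
F7 | step 7 | methyl (E)-3-[(3R,6R)-6-(hydroxymethyl)-3,6-dimethyl-3,6-dihydro-1,2-dioxin-3-yl]prop-2-enoate | C[C@]1(CO)C=C[C@](C)(/C=C/C(=O)OC)OO1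
F8 | step 7 | methyl (E)-3-[(3R,6R)-6-formyl-3,6-dimethyl-3,6-dihydro-1,2-dioxin-3-yl]prop-2-enoate | C[C@]1(C=O)C=C[C@](C)(/C=C/C(=O)OC)OO1
F9 | step 7 | methyl (E)-3-{(3R,6S)-3,6-dimethyl-6-[(Z)-8-phenyloct-1-enyl]-3,6-dihydro-1,2-dioxin-3-yl}prop-2-enoate | C[C@]1(/C=C\CCCCCCc2ccccc2)C=C[C@](C)(/C=C/C(=O)OC)OO1
F10 | step 5 | (2R)-2-hydroperoxy-2-methyl-4-(trimethylsilyl)but-3-yn-1-ol | C[C@](OO)(CO)C#C[Si](C)(C)C
F11 | step 5 | methyl 3-{(6R)-3,6-dimethyl-6-[(trimethylsilyl)ethynyl]-1,2,4-trioxan-3-yl}propanoate (both C3 epimers) | C[C@@]1(C#C[Si](C)(C)C)COC(C)(CCC(=O)OC)OO1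
F12 | step 5 | methyl 3-{(6R)-6-[(Z)-2-(dicyclohexylboranyl)-2-(trimethylsilyl)ethenyl]-3,6-dimethyl-1,2,4-trioxan-3-yl}propanoate | C[C@@]1(/C=C(\[Si](C)(C)C)B(C2CCCCC2)C2CCCCC2)COC(C)(CCC(=O)OC)OO1
F13 | step 4 | (S)-2-[(Z)-2-iodoethenyl]-2-methyloxirane | C[C@@]1(CO1)/C=C\I
F14 | step 4 | (Z)-2-[(S)-2-methyloxiran-2-yl]ethenyllithium | C[C@@]1(CO1)/C=C\[Li]
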